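**Plan**
1. Retrosynthesis first removes three MOM ethers, then cuts the C2–C5' biaryl bond (Suzuki–Miyaura) into a ring A 2-bromobenzofuran and a ring B chroman-5-boronate (unprimed atoms: benzofuran; primed atoms: chroman).
2. Ring B carries its 2,2-dimethylpyran ring (O1', C2', C3', C4') fused at C4a'–C8a' on the side of C5', the carbon that holds the benzofuran. C4' is a benzylic CH2 ortho to a ring oxygen, the retron of an ortho-quinone methide, so O1'–C2' and C3'–C4' are cut together to a 2-hydroxybenzyl alcohol and isobutene.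
3. That alcohol comes from 2-bromo-4,6-dimethoxybenzaldehyde: the formyl carbon becomes C4' and the bromine marks C5'.
4. Ring A: the furan is cut at O1–C2 (Ullmann-type closure) and C2=C3 (dibromo-olefination of a salicylaldehyde); the C7–CMe2 bond is cut by a retro-Claisen to the prenyl ether of bis-MOM phloroglucinaldehyde.
5. Forward order: pyran ring of ring B (step 4) and borylation; reverse prenylation and furan ring of ring A (step 10); union of the two halves (step 11); deprotection (step 12).
6. The target has no stereocentre and no stereogenic double bond, so no stereochemistry has to be set.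

Key step: step 4

Assumption: 2-bromo-4,6-dimethoxybenzaldehyde and isobutene are taken as purchasable, and the SMILES of the target is taken as complete because the molecule is achiral.

**Route**

Step 1
Reactants: 1 2-bromo-4,6-dimethoxybenzaldehyde
Product: 2 2-bromo-4,6-dihydroxybenzaldehyde
Conditions: BBr3 (4 equiv), CH2Cl2, −78 °C to rt; then H2O
Reagents that add atoms: none
Why: Lewis acid O-demethylation with BBr3 should cleave both aryl methyl ethers (the ortho one first, through chelation to the formyl oxygen) while the aldehyde and the aryl bromide are inert.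

Step 2
Reactants: 2 2-bromo-4,6-dihydroxybenzaldehyde
Product: 3 2-bromo-6-hydroxy-4-(methoxymethoxy)benzaldehyde
Conditions: MOMCl (1.05 equiv), K2CO3, acetone, 0 °C to rt
Reagents that add atoms: chloromethyl methyl ether (MOMCl), COCCl
Why: Williamson-type O-alkylation should take place only at the 4-OH, which is the more acidic hydroxyl and is not held in the hydrogen bond to the formyl group that deactivates the 6-OH.

Step 3
Reactants: 3 2-bromo-6-hydroxy-4-(methoxymethoxy)benzaldehyde
Product: 4 3-bromo-2-(hydroxymethyl)-5-(methoxymethoxy)phenol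
Conditions: NaBH4, MeOH/THF, 0 °C; aq NH4Cl work-up
Reagents that add atoms: none
Why: Hydride reduction of the aldehyde with NaBH4 is fast at 0 °C and leaves the aryl bromide and the acetal untouched; the neutral work-up avoids premature ionisation of the salicyl alcohol.

Step 4
Reactants: 4 3-bromo-2-(hydroxymethyl)-5-(methoxymethoxy)phenol; 5 2-methylpropene (isobutene)
Product: 7 5-bromo-7-(methoxymethoxy)-2,2-dimethylchroman, via ortho-quinone methide 6 (not isolated)
Conditions: isobutene (about 30 equiv, condensed in at −78 °C), toluene (0.05 M), sealed steel autoclave, 160 °C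
Reagents that add atoms: none
Why: Heating expels water from the 2-hydroxybenzyl alcohol, helped by the alkoxy group para to the benzylic carbon, and gives ortho-quinone methide 6, an electron-poor 1-oxadiene. Isobutene adds to it in an inverse-electron-demand hetero-Diels–Alder reaction, the known thermal route from salicyl alcohols and 1,1-disubstituted alkenes to 2,2-dialkylchromans. The pyran ring closes by an asynchronous concerted [4+2] cycloaddition in which C4'–C3' forms ahead of O1'–C2', and rearomatisation of the benzene ring makes the addition irreversible. No stereocentre is created. The step needs regio- and chemoselectivity: the nucleophilic CH2 terminus of isobutene attacks the methide carbon so that the carbon with tertiary-cation character ends on oxygen, only the single free phenol next to the CH2OH group can enter the ring, and high dilution with a large excess of alkene should suppress self-condensation of 6.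

Step 5
Reactants: 7 5-bromo-7-(methoxymethoxy)-2,2-dimethylchroman
Product: 8 2-[7-(methoxymethoxy)-2,2-dimethylchroman-5-yl]-4,4,5,5-tetramethyl-1,3,2-dioxaborolane
Conditions: B2pin2, Pd(dppf)Cl2 (5 mol %), KOAc, 1,4-dioxane, 90 °C
Reagents that add atoms: bis(pinacolato)diboron, CC1(C)OB(OC1(C)C)B1OC(C)(C)C(C)(C)O1
Why: Miyaura borylation (oxidative addition of the aryl bromide to zerovalent palladium, acetate-assisted transmetalation with B2pin2, reductive elimination) should give the pinacol boronate without affecting the MOM ether or the chroman.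

Step 6
Reactants: 9 2,4,6-trihydroxybenzaldehyde
Product: 10 2-hydroxy-4,6-bis(methoxymethoxy)benzaldehyde
Conditions: MOMCl (2.2 equiv), K2CO3, acetone, 0 °C to rt
Reagents that add atoms: chloromethyl methyl ether (MOMCl), COCCl
Why: O-alkylation with MOMCl (acetal protection) should stop at the bis-ether because the last hydroxyl is held in a strong hydrogen bond to the formyl group.

Step 7
Reactants: 10 2-hydroxy-4,6-bis(methoxymethoxy)benzaldehyde; 11 1-bromo-3-methylbut-2-ene (prenyl bromide)
Product: 12 2,4-bis(methoxymethoxy)-6-[(3-methylbut-2-en-1-yl)oxy]benzaldehyde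
Conditions: K2CO3, DMF, rt
Reagents that add atoms: none
Why: Williamson ether synthesis; in DMF the phenoxide of the chelated hydroxyl should be alkylated on oxygen by the primary allylic bromide (SN2).

Step 8
Reactants: 12 2,4-bis(methoxymethoxy)-6-[(3-methylbut-2-en-1-yl)oxy]benzaldehyde
Product: 14 2-hydroxy-4,6-bis(methoxymethoxy)-3-(2-methylbut-3-en-2-yl)benzaldehyde, via cyclohexadienone 13 (not isolated)
Conditions: Eu(fod)3 (10 mol %; fod = 6,6,7,7,8,8,8-heptafluoro-2,2-dimethyloctane-3,5-dionate), CHCl3, 55 °C
Reagents that add atoms: none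
Why: Aromatic Claisen rearrangement accelerated by chelation of Eu(fod)3 between the formyl and ether oxygens; the [3,3] shift delivers the inverted 1,1-dimethylallyl unit to the only free ortho carbon (ring carbon 3), and at this low temperature dienone 13 should tautomerise to the phenol before a Cope shift to ring carbon 5 can compete.

Step 9
Reactants: 14 2-hydroxy-4,6-bis(methoxymethoxy)-3-(2-methylbut-3-en-2-yl)benzaldehyde
Product: 15 2-(2,2-dibromoethenyl)-3,5-bis(methoxymethoxy)-6-(2-methylbut-3-en-2-yl)phenol
Conditions: CBr4, PPh3, Zn dust, CH2Cl2, rt (ylide formed first); then 14, 0 °C to rt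
Reagents that add atoms: carbon tetrabromide, BrC(Br)(Br)Br
Why: Ramirez (Corey–Fuchs) dibromo-olefination; the ylide Ph3P=CBr2, generated with zinc so that neither HBr nor Ph3PBr2 is present, should convert the aldehyde into the 1,1-dibromoalkene in a Wittig reaction that tolerates the hydrogen-bonded phenol, the MOM ethers and the alkene.

Step 10
Reactants: 15 2-(2,2-dibromoethenyl)-3,5-bis(methoxymethoxy)-6-(2-methylbut-3-en-2-yl)phenol
Product: 16 2-bromo-4,6-bis(methoxymethoxy)-7-(2-methylbut-3-en-2-yl)-1-benzofuran
Conditions: CuI (5 mol %), K3PO4, THF, 80 °C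
Reagents that add atoms: none
Why: Copper-catalysed intramolecular Ullmann-type C–O coupling of the phenol with the vinylic bromide cis to the ring should close the five-membered furan and leave the second bromine at C2.

Step 11
Reactants: 16 2-bromo-4,6-bis(methoxymethoxy)-7-(2-methylbut-3-en-2-yl)-1-benzofuran; 8 2-[7-(methoxymethoxy)-2,2-dimethylchroman-5-yl]-4,4,5,5-tetramethyl-1,3,2-dioxaborolane
Product: 17 2-[7-(methoxymethoxy)-2,2-dimethylchroman-5-yl]-4,6-bis(methoxymethoxy)-7-(2-methylbut-3-en-2-yl)-1-benzofuran
Conditions: Pd(dppf)Cl2 (5 mol %), K3PO4, 1,4-dioxane/H2O, 85 °C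
Reagents that add atoms: none
Why: Suzuki–Miyaura cross-coupling; the activated 2-bromobenzofuran adds oxidatively to palladium and couples with the aryl boronate under aqueous phosphate, forming the C2–C5' bond without touching the remote vinyl group.

Step 12
Reactants: 17 2-[7-(methoxymethoxy)-2,2-dimethylchroman-5-yl]-4,6-bis(methoxymethoxy)-7-(2-methylbut-3-en-2-yl)-1-benzofuran
Product: 18 2-(7-hydroxy-2,2-dimethylchroman-5-yl)-7-(2-methylbut-3-en-2-yl)-1-benzofuran-4,6-diol (CNP0300714.0)
Conditions: HCl (2 M aq)/MeOH, 45 °C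
Reagents that add atoms: none
Why: Acid-catalysed acetal solvolysis should remove the three MOM ethers; the monosubstituted vinyl group of the 1,1-dimethylallyl unit would need a secondary cation to cyclise onto the neighbouring phenol, so it should survive dilute acid at mild temperature.

**Compound list**
1 | 2-bromo-4,6-dimethoxybenzaldehyde | COc1cc(Br)c(C=O)c(OC)c1 | starting material
2 | 2-bromo-4,6-dihydroxybenzaldehyde | O=Cc1c(O)cc(O)cc1Br | intermediate
3 | 2-bromo-6-hydroxy-4-(methoxymethoxy)benzaldehyde | COCOc1cc(O)c(C=O)c(Br)c1 | intermediate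
4 | 3-bromo-2-(hydroxymethyl)-5-(methoxymethoxy)phenol | COCOc1cc(O)c(CO)c(Br)c1 | intermediate
5 | 2-methylpropene (isobutene) | C=C(C)C | starting material
6 | 5-bromo-3-(methoxymethoxy)-6-methylidenecyclohexa-2,4-dien-1-one (ortho-quinone methide) | C=C1C(=O)C=C(OCOC)C=C1Br | intermediate (not isolated)
7 | 5-bromo-7-(methoxymethoxy)-2,2-dimethylchroman | COCOc1cc(Br)c2CCC(C)(C)Oc2c1 | intermediate
8 | 2-[7-(methoxymethoxy)-2,2-dimethylchroman-5-yl]-4,4,5,5-tetramethyl-1,3,2-dioxaborolane | COCOc1cc(B2OC(C)(C)C(C)(C)O2)c2CCC(C)(C)Oc2c1 | intermediate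
9 | 2,4,6-trihydroxybenzaldehyde | O=Cc1c(O)cc(O)cc1O | starting material
10 | 2-hydroxy-4,6-bis(methoxymethoxy)benzaldehyde | COCOc1cc(O)c(C=O)c(OCOC)c1 | intermediate
11 | 1-bromo-3-methylbut-2-ene | CC(C)=CCBr | starting material
12 | 2,4-bis(methoxymethoxy)-6-[(3-methylbut-2-en-1-yl)oxy]benzaldehyde | COCOc1cc(OCC=C(C)C)c(C=O)c(OCOC)c1 | intermediate
13 | 2,4-bis(methoxymethoxy)-5-(2-methylbut-3-en-2-yl)-6-oxocyclohexa-1,3-diene-1-carbaldehyde (racemic dienone) | C=CC(C)(C)C1C(=O)C(C=O)=C(OCOC)C=C1OCOC | intermediate (not isolated)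
14 | 2-hydroxy-4,6-bis(methoxymethoxy)-3-(2-methylbut-3-en-2-yl)benzaldehyde | C=CC(C)(C)c1c(O)c(C=O)c(OCOC)cc1OCOC | intermediate
15 | 2-(2,2-dibromoethenyl)-3,5-bis(methoxymethoxy)-6-(2-methylbut-3-en-2-yl)phenol | C=CC(C)(C)c1c(O)c(C=C(Br)Br)c(OCOC)cc1OCOC | intermediate
16 | 2-bromo-4,6-bis(methoxymethoxy)-7-(2-methylbut-3-en-2-yl)-1-benzofuran | C=CC(C)(C)c1c(OCOC)cc(OCOC)c2cc(Br)oc12 | intermediate
17 | 2-[7-(methoxymethoxy)-2,2-dimethylchroman-5-yl]-4,6-bis(methoxymethoxy)-7-(2-methylbut-3-en-2-yl)-1-benzofuran | C=CC(C)(C)c1c(OCOC)cc(OCOC)c2cc(-c3cc(OCOC)cc4c3CCC(C)(C)O4)oc12 | intermediate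
18 | 2-(7-hydroxy-2,2-dimethylchroman-5-yl)-7-(2-methylbut-3-en-2-yl)-1-benzofuran-4,6-diol | C=CC(C)(C)c1c(O)cc(O)c2cc(-c3cc(O)cc4c3CCC(C)(C)O4)oc12 | target

**Step count**
Total: 12 steps. Longest linear sequence: 7 steps (steps 1–5, 11, 12; the ring A branch, steps 6–10, 11, 12, is equally long).

**Steps most likely to fail**

Step 4. The quinone methide 6 may condense with itself or with unreacted 4 faster than the unactivated, gaseous alkene captures it, and the MOM acetal may be lost at the temperature needed. The fallback sets out from 3 and comes back at 7; it closes the pyran ring by an oxa-6π electrocyclisation instead of a cycloaddition. Addition of 2-methylprop-1-enylmagnesium bromide (3 equiv, THF, 0 °C) to aldehyde 3 should give 3-bromo-2-(1-hydroxy-3-methylbut-2-en-1-yl)-5-(methoxymethoxy)phenol F1. Warming F1 in toluene expels water to the vinylogous quinone methide 5-bromo-3-(methoxymethoxy)-6-(3-methylbut-2-en-1-ylidene)cyclohexa-2,4-dien-1-one F2, which closes to 5-bromo-7-(methoxymethoxy)-2,2-dimethyl-2H-chromene F3. Diimide (TsNHNH2, NaOAc, DME/H2O, reflux) then saturates the C3'=C4' bond without touching the aryl bromide and gives 7.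

Step 8. The allyl unit may travel on from dienone 13 by a Cope shift to ring carbon 5, or ionise under the Lewis acid, so that a normal prenyl group ends up para to the oxygen instead of the reverse prenyl group ortho to it. The fallback sets out from 9 and 11 and comes back at 14; it places the ether on the 4-oxygen, whose para position is blocked by the formyl group and whose two ortho positions are equivalent. Alkylation of 9 at its most acidic 4-OH with 11 (1 equiv, K2CO3, acetone) should give 2,6-dihydroxy-4-[(3-methylbut-2-en-1-yl)oxy]benzaldehyde F4. Thermal Claisen rearrangement (N,N-diethylaniline, 180 °C) should give 2,4,6-trihydroxy-3-(2-methylbut-3-en-2-yl)benzaldehyde F5. MOMCl (2 equiv) and K2CO3 should then protect the 4-OH and the unhindered 6-OH and leave the hindered, hydrogen-bonded 2-OH free, which is 14.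

Step 9. The stabilised ylide may fail to add to the hindered, electron-rich, hydrogen-bonded aldehyde, the free phenol may quench it, or ZnBr2 may strip a MOM ether. The fallback sets out from 7 and 14 and comes back at 17 (steps 5, 9, 10 and 11 are then not needed); it closes the furan by an intramolecular aldol-type condensation of a benzyl aryl ether.
- Bromine–lithium exchange on 7 (n-BuLi, THF, −78 °C) gives [7-(methoxymethoxy)-2,2-dimethylchroman-5-yl]lithium F6, which is quenched with DMF to 7-(methoxymethoxy)-2,2-dimethylchroman-5-carbaldehyde F7.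
- NaBH4 gives [7-(methoxymethoxy)-2,2-dimethylchroman-5-yl]methanol F8, and CBr4/PPh3 (Appel reaction) gives 5-(bromomethyl)-7-(methoxymethoxy)-2,2-dimethylchroman F9.
- Alkylation of phenol 14 with F9 (K2CO3, DMF) gives 2-{[7-(methoxymethoxy)-2,2-dimethylchroman-5-yl]methoxy}-4,6-bis(methoxymethoxy)-3-(2-methylbut-3-en-2-yl)benzaldehyde F10.
- The phosphazene base P4-t-Bu in toluene at reflux should deprotonate the benzylic CH2; the carbanion adds to the aldehyde and loss of water gives 17.

**Further compounds**
F1 | step 4 | 3-bromo-2-(1-hydroxy-3-methylbut-2-en-1-yl)-5-(methoxymethoxy)phenol (racemic) | CC(C)=CC(O)c1c(O)cc(OCOC)cc1Br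
F2 | step 4 | 5-bromo-3-(methoxymethoxy)-6-(3-methylbut-2-en-1-ylidene)cyclohexa-2,4-dien-1-one | CC(C)=CC=C1C(=O)C=C(OCOC)C=C1Br
F3 | step 4 | 5-bromo-7-(methoxymethoxy)-2,2-dimethyl-2H-chromene | COCOc1cc(Br)c2C=CC(C)(C)Oc2c1
F4 | step 8 | 2,6-dihydroxy-4-[(3-methylbut-2-en-1-yl)oxy]benzaldehyde | CC(C)=CCOc1cc(O)c(C=O)c(O)c1
F5 | step 8 | 2,4,6-trihydroxy-3-(2-methylbut-3-en-2-yl)benzaldehyde | C=CC(C)(C)c1c(O)cc(O)c(C=O)c1O
F6 | step 9 | [7-(methoxymethoxy)-2,2-dimethylchroman-5-yl]lithium | [Li]c1cc(OCOC)cc2OC(C)(C)CCc12
F7 | step 9 | 7-(methoxymethoxy)-2,2-dimethylchroman-5-carbaldehyde | COCOc1cc(C=O)c2CCC(C)(C)Oc2c1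
F8 | step 9 | [7-(methoxymethoxy)-2,2-dimethylchroman-5-yl]methanol | COCOc1cc(CO)c2CCC(C)(C)Oc2c1
F9 | step 9 | 5-(bromomethyl)-7-(methoxymethoxy)-2,2-dimethylchroman | COCOc1cc(CBr)c2CCC(C)(C)Oc2c1
F10 | step 9 | 2-{[7-(methoxymethoxy)-2,2-dimethylchroman-5-yl]methoxy}-4,6-bis(methoxymethoxy)-3-(2-methylbut-3-en-2-yl)benzaldehyde | C=CC(C)(C)c1c(OCc2cc(OCOC)cc3OC(C)(C)CCc23)c(C=O)c(OCOC)cc1OCOC
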